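## Retrosynthetic overview

1. The target comes from its C1 ketone by hydride delivery to the open (exo) face of the bridged oxolan-3-one.
2. Key step: the ten-membered carbocycle (C2–C3 bond) and the oxolane (O10–C3 bond) close in one operation, by an intramolecular Mukaiyama addition of the C1 enol silane to the C3 Z-enal acetal followed by capture of the allylic C3 cation by the C10 silyl ether.
3. The seco precursor comes from a Mitsunobu angeloylation (inversion at C8) of the product of an indium Barbier coupling (C7–C8) between a butenolide allylic bromide and a keto aldehyde.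
4. The butenolide (lactone ring, formed first, by ring-closing metathesis) is built from propargyl alcohol, acrolein and 2-(bromomethyl)acrylic acid; the keto aldehyde (C10) comes from (R)-lactic acid.
5. Ring order: lactone, then carbocycle and oxolane together.

Assumption: germacrane numbering (C1–C15) is used for locants, and an in-flask compound gets its own number only where a step is run in two stages in one flask.

## Route

Step 1
Reactants: 1 prop-2-yn-1-ol
Product: 3 (2Z)-3-iodo-2-methylprop-2-en-1-ol, via alkenylmagnesium alkoxide 2 (not isolated)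
Conditions: MeMgBr (2.5 equiv), CuI (10 mol%), THF, −10 °C → rt; then I2, −78 → 0 °C
Reagents that add atoms: methylmagnesium bromide, C[Mg]Br; iodine, II
Why: Copper-catalysed anti-carbomagnesiation of the propargylic alkoxide through a five-membered magnesium chelate puts the methyl on the internal carbon and the metal (then iodine) cis to CH2O, which fixes the Z geometry of the later C4=C5 bond.

Step 2
Reactants: 3 (2Z)-3-iodo-2-methylprop-2-en-1-ol
Product: 4 (2Z)-3-iodo-2-methylprop-2-enal
Conditions: MnO2, CH2Cl2, rt, dark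
Reagents that add atoms: none
Why: Neutral heterogeneous MnO2 oxidation of an allylic alcohol gives the enal without acid or base that could isomerise the Z-iodoalkene.

Step 3
Reactants: 4 (2Z)-3-iodo-2-methylprop-2-enal
Product: 5 (1Z)-1-iodo-3,3-dimethoxy-2-methylprop-1-ene
Conditions: HC(OMe)3, PPTS (cat.), MeOH, 0 °C → rt
Reagents that add atoms: trimethyl orthoformate, COC(OC)OC
Why: Mild acid-catalysed acetalisation masks the C3 aldehyde through the organolithium, metathesis and Barbier steps and stores it as the latent oxocarbenium ion of the key step.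

Step 4
Reactants: 5 (1Z)-1-iodo-3,3-dimethoxy-2-methylprop-1-ene; 6 acrolein
Product: 8 rac-(4Z)-6,6-dimethoxy-5-methylhexa-1,4-dien-3-ol, via alkenyllithium 7 (not isolated)
Conditions: t-BuLi (2.05 equiv), Et2O, −78 °C; then acrolein, −78 °C; H2O
Reagents that add atoms: none
Why: Iodine–lithium exchange retains the alkene geometry (the cis acetal chelates lithium) and the alkenyllithium adds 1,2 to acrolein, giving the C6 carbinol as a racemate.

Step 5
Reactants: 8 rac-(4Z)-6,6-dimethoxy-5-methylhexa-1,4-dien-3-ol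
Product: 9 (3S,4Z)-6,6-dimethoxy-5-methylhexa-1,4-dien-3-ol
Conditions: Novozym 435 (CAL-B), vinyl acetate, MTBE, rt, to about 52% conversion
Reagents that add atoms: none
Why: Lipase kinetic resolution acylates the (R)-alcohol (Kazlauskas rule, vinyl as the medium and the Z-alkenyl acetal as the large group) and leaves the (S)-alcohol, which carries the C6 configuration of the target.

Step 6
Reactants: 9 (3S,4Z)-6,6-dimethoxy-5-methylhexa-1,4-dien-3-ol; 10 2-(bromomethyl)prop-2-enoic acid
Product: 11 (3S,4Z)-6,6-dimethoxy-5-methylhexa-1,4-dien-3-yl 2-(bromomethyl)prop-2-enoate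
Conditions: DCC, DMAP (5 mol%), CH2Cl2, 0 °C
Reagents that add atoms: none
Why: Steglich esterification acylates the secondary alcohol at 0 °C without touching the stereocentre or the acetal.

Step 7
Reactants: 11 (3S,4Z)-6,6-dimethoxy-5-methylhexa-1,4-dien-3-yl 2-(bromomethyl)prop-2-enoate
Product: 12 (5R)-3-(bromomethyl)-5-[(1Z)-3,3-dimethoxy-2-methylprop-1-en-1-yl]furan-2(5H)-one
Conditions: Hoveyda–Grubbs II (5 mol%), CH2Cl2 (5 mM), 40 °C
Reagents that add atoms: none
Why: Ring-closing metathesis between the vinyl group and the acrylate closes the five-membered butenolide (the lactone ring) while the trisubstituted Z-alkene stays inert, and it leaves the allylic bromide needed for the Barbier coupling.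

Step 8
Reactants: 13 (R)-lactic acid; 14 pivalaldehyde
Product: 15 (2R,5R)-2-tert-butyl-5-methyl-1,3-dioxolan-4-one
Conditions: TsOH (cat.), pentane, Dean–Stark reflux; cis isomer crystallised at −78 °C
Reagents that add atoms: none
Why: Acid-catalysed acetalisation gives mainly the cis dioxolanone, the template for self-regeneration of the stereocentre (Seebach).

Step 9
Reactants: 15 (2R,5R)-2-tert-butyl-5-methyl-1,3-dioxolan-4-one; 16 allyl bromide
Product: 18 (2R,5S)-2-tert-butyl-5-methyl-5-(prop-2-en-1-yl)-1,3-dioxolan-4-one, via lithium enolate 17 (not isolated)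
Conditions: LDA, THF, −78 °C; then allyl bromide, −78 → −30 °C
Reagents that add atoms: none
Why: The enolate is alkylated anti to the tert-butyl group, so allyl replaces H with retention (Seebach alkylation) and sets the quaternary C10 centre.

Step 10
Reactants: 18 (2R,5S)-2-tert-butyl-5-methyl-5-(prop-2-en-1-yl)-1,3-dioxolan-4-one
Product: 19 (3S)-3-hydroxy-3-methylhex-5-en-2-one
Conditions: MeLi (1.05 equiv), Et2O, −78 °C; H2O
Reagents that add atoms: methyllithium, C[Li]
Why: Methyllithium adds once to the acylal-type lactone carbonyl, and the stable tetrahedral adduct collapses on work-up to the methyl ketone and pivalaldehyde without touching C10.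

Step 11
Reactants: 19 (3S)-3-hydroxy-3-methylhex-5-en-2-one
Product: 20 (3S)-3-methyl-3-(triethylsilyloxy)hex-5-en-2-one
Conditions: TESOTf, 2,6-lutidine, CH2Cl2, −78 → 0 °C
Reagents that add atoms: triethylsilyl triflate, CC[Si](CC)(CC)OS(=O)(=O)C(F)(F)F
Why: Silyl triflate silylation of the tertiary alcohol blocks retro-aldol and dehydration of the coming β-oxy aldehyde and provides the silyl ether that acts as the oxygen nucleophile in the key step.

Step 12
Reactants: 20 (3S)-3-methyl-3-(triethylsilyloxy)hex-5-en-2-one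
Product: 22 (3S)-3-methyl-4-oxo-3-(triethylsilyloxy)pentanal, via secondary ozonide 21 (not isolated)
Conditions: O3, CH2Cl2, −78 °C; then PPh3, −78 °C → rt
Reagents that add atoms: ozone, [O-][O+]=O
Why: Ozonolysis of the only alkene with reductive work-up gives the C8 aldehyde under neutral conditions.

Step 13
Reactants: 12 (5R)-3-(bromomethyl)-5-[(1Z)-3,3-dimethoxy-2-methylprop-1-en-1-yl]furan-2(5H)-one; 22 (3S)-3-methyl-4-oxo-3-(triethylsilyloxy)pentanal
Product: 23 (4R,5R)-5-[(1Z)-3,3-dimethoxy-2-methylprop-1-en-1-yl]-4-[(1S,3S)-1-hydroxy-3-methyl-4-oxo-3-(triethylsilyloxy)pentyl]-3-methylideneoxolan-2-one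
Conditions: In powder, DMF, rt
Reagents that add atoms: none
Why: In this indium Barbier allylation the allylindium reacts at ring carbon C7 anti to the C6 substituent (trans lactone), and the chair Zimmerman–Traxler transition state of the ring-fixed E-type allyl unit gives the anti (7R,8S) alcohol; the aldehyde reacts in preference to the hindered ketone.

Step 14
Reactants: 23 (4R,5R)-5-[(1Z)-3,3-dimethoxy-2-methylprop-1-en-1-yl]-4-[(1S,3S)-1-hydroxy-3-methyl-4-oxo-3-(triethylsilyloxy)pentyl]-3-methylideneoxolan-2-one; 24 angelic acid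
Product: 25 (1R,3S)-1-[(2R,3R)-2-[(1Z)-3,3-dimethoxy-2-methylprop-1-en-1-yl]-4-methylidene-5-oxooxolan-3-yl]-3-methyl-4-oxo-3-(triethylsilyloxy)pentyl (2Z)-2-methylbut-2-enoate
Conditions: PPh3, DIAD, toluene, 0 °C → rt
Reagents that add atoms: none
Why: Mitsunobu esterification installs the angelate with SN2 inversion, turning 8S into the required 8R under neutral conditions that do not isomerise angelate to tiglate.

Step 15
Reactants: 25 (1R,3S)-1-[(2R,3R)-2-[(1Z)-3,3-dimethoxy-2-methylprop-1-en-1-yl]-4-methylidene-5-oxooxolan-3-yl]-3-methyl-4-oxo-3-(triethylsilyloxy)pentyl (2Z)-2-methylbut-2-enoate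
Product: 27 (3S,6R,7R,8R,10S)-8-angeloyloxy-3,10-epoxy-1-oxogermacra-4Z,11(13)-dien-12,6-olide, via trimethylsilyl enol ether 26 (not isolated)
Conditions: i-Pr2NEt (1.5 equiv), TMSOTf (1.3 equiv), CH2Cl2, 0 °C; then dilute to 1 mM, TMSOTf (0.5 equiv), −78 → −20 °C
Reagents that add atoms: none
Why: Proposed new method: the methyl ketone is silylated in the flask, TMSOTf then ionises the Z-enal acetal to an alkenyl oxocarbenium ion that the enol silane attacks at C3 (an intramolecular Mukaiyama addition to an acetal at high dilution, closing the ten-membered ring), and the resulting allylic C3 methyl ether ionises again and is trapped by the C10 triethylsilyl ether oxygen to close the oxolane (as in the oxocarbenium/enolate recombination of a Petasis–Ferrier rearrangement to oxolan-3-ones), so both rings form in one operation and C3 can only bond cis across the bridge, its configuration following from C10; the closest known chemistry is one-pot enol silane formation/Mukaiyama addition to acetals and silyl-ether capture of oxocarbenium ions.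

Step 16
Reactants: 27 (3S,6R,7R,8R,10S)-8-angeloyloxy-3,10-epoxy-1-oxogermacra-4Z,11(13)-dien-12,6-olide
Product: 28 (1S,3S,6R,7R,8R,10S)-8-angeloyloxy-3,10-epoxy-1-hydroxygermacra-4Z,11(13)-dien-12,6-olide
Conditions: NaBH4, CeCl3·7H2O, MeOH, −78 → −40 °C
Reagents that add atoms: none
Why: In this Luche reduction hydride adds to the exo face of the bridged oxolan-3-one (the C10 methyl side, away from the C4–C9 bridge), giving the endo 1S alcohol, while cerium suppresses conjugate reduction of the α-methylene lactone and the angelate.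

## Compound list

1 | prop-2-yn-1-ol | C#CCO | starting material
2 | bromomagnesium (2Z)-3-(bromomagnesio)-2-methylprop-2-en-1-olate | Br[Mg]/C=C(/C)CO[Mg]Br | intermediate
3 | (2Z)-3-iodo-2-methylprop-2-en-1-ol | OC/C(C)=C\I | intermediate
4 | (2Z)-3-iodo-2-methylprop-2-enal | O=C/C(C)=C\I | intermediate
5 | (1Z)-1-iodo-3,3-dimethoxy-2-methylprop-1-ene | COC(OC)/C(C)=C\I | intermediate
6 | acrolein | C=CC=O | starting material
7 | [(1Z)-3,3-dimethoxy-2-methylprop-1-en-1-yl]lithium | [Li]/C=C(/C)C(OC)OC | intermediate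
8 | rac-(4Z)-6,6-dimethoxy-5-methylhexa-1,4-dien-3-ol | C=CC(O)/C=C(/C)C(OC)OC | intermediate
9 | (3S,4Z)-6,6-dimethoxy-5-methylhexa-1,4-dien-3-ol | O[C@H](/C=C(/C)C(OC)OC)C=C | intermediate
10 | 2-(bromomethyl)prop-2-enoic acid | C=C(CBr)C(=O)O | starting material
11 | (3S,4Z)-6,6-dimethoxy-5-methylhexa-1,4-dien-3-yl 2-(bromomethyl)prop-2-enoate | C=C(CBr)C(=O)O[C@H](/C=C(/C)C(OC)OC)C=C | intermediate
12 | (5R)-3-(bromomethyl)-5-[(1Z)-3,3-dimethoxy-2-methylprop-1-en-1-yl]furan-2(5H)-one | O=C1O[C@H](/C=C(/C)C(OC)OC)C=C1CBr | intermediate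
13 | (R)-lactic acid | C[C@@H](O)C(=O)O | starting material
14 | pivalaldehyde | CC(C)(C)C=O | starting material
15 | (2R,5R)-2-tert-butyl-5-methyl-1,3-dioxolan-4-one | C[C@H]1O[C@@H](C(C)(C)C)OC1=O | intermediate
16 | allyl bromide | C=CCBr | starting material
17 | lithium (2R)-2-tert-butyl-5-methyl-1,3-dioxol-4-olate | CC1=C(O[Li])O[C@H](C(C)(C)C)O1 | intermediate
18 | (2R,5S)-2-tert-butyl-5-methyl-5-(prop-2-en-1-yl)-1,3-dioxolan-4-one | C[C@@]1(CC=C)O[C@@H](C(C)(C)C)OC1=O | intermediate
19 | (3S)-3-hydroxy-3-methylhex-5-en-2-one | CC(=O)[C@@](C)(O)CC=C | intermediate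
20 | (3S)-3-methyl-3-(triethylsilyloxy)hex-5-en-2-one | CC(=O)[C@@](C)(O[Si](CC)(CC)CC)CC=C | intermediate
21 | (3S)-3-methyl-3-(triethylsilyloxy)-4-(1,2,4-trioxolan-3-yl)butan-2-one (epimers at the trioxolane carbon) | CC(=O)[C@@](C)(O[Si](CC)(CC)CC)CC1OOCO1 | intermediate
22 | (3S)-3-methyl-4-oxo-3-(triethylsilyloxy)pentanal | CC(=O)[C@@](C)(O[Si](CC)(CC)CC)CC=O | intermediate
23 | (4R,5R)-5-[(1Z)-3,3-dimethoxy-2-methylprop-1-en-1-yl]-4-[(1S,3S)-1-hydroxy-3-methyl-4-oxo-3-(triethylsilyloxy)pentyl]-3-methylideneoxolan-2-one | C=C1C(=O)O[C@H](/C=C(/C)C(OC)OC)[C@H]1[C@@H](O)C[C@](C)(O[Si](CC)(CC)CC)C(C)=O | intermediate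
24 | angelic acid, (2Z)-2-methylbut-2-enoic acid | C/C=C(/C)C(=O)O | starting material
25 | (1R,3S)-1-[(2R,3R)-2-[(1Z)-3,3-dimethoxy-2-methylprop-1-en-1-yl]-4-methylidene-5-oxooxolan-3-yl]-3-methyl-4-oxo-3-(triethylsilyloxy)pentyl (2Z)-2-methylbut-2-enoate | C=C1C(=O)O[C@H](/C=C(/C)C(OC)OC)[C@H]1[C@H](OC(=O)/C(C)=C\C)C[C@](C)(O[Si](CC)(CC)CC)C(C)=O | intermediate
26 | (1R,3S)-1-[(2R,3R)-2-[(1Z)-3,3-dimethoxy-2-methylprop-1-en-1-yl]-4-methylidene-5-oxooxolan-3-yl]-3-methyl-3-(triethylsilyloxy)-4-(trimethylsilyloxy)pent-4-en-1-yl (2Z)-2-methylbut-2-enoate | C=C1C(=O)O[C@H](/C=C(/C)C(OC)OC)[C@H]1[C@H](OC(=O)/C(C)=C\C)C[C@](C)(O[Si](CC)(CC)CC)C(=C)O[Si](C)(C)C | intermediate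
27 | (3S,6R,7R,8R,10S)-8-angeloyloxy-3,10-epoxy-1-oxogermacra-4Z,11(13)-dien-12,6-olide | C=C1C(=O)O[C@@H]2/C=C(/C)[C@@H]3CC(=O)[C@](C)(C[C@@H](OC(=O)/C(C)=C\C)[C@@H]12)O3 | intermediate
28 | (1S,3S,6R,7R,8R,10S)-8-angeloyloxy-3,10-epoxy-1-hydroxygermacra-4Z,11(13)-dien-12,6-olide (CNP0213894.1) | C=C1C(=O)O[C@@H]2/C=C(/C)[C@@H]3C[C@H](O)[C@](C)(C[C@@H](OC(=O)/C(C)=C\C)[C@@H]12)O3 | target

## Step count and risks

Total steps: 16. Longest linear sequence: 11 steps (steps 1–7, then 13–16).

**Step 15** is the most likely to fail, because closing a ten-membered ring by a cationic Mukaiyama addition has no direct precedent. The fallback sets out from 25 and comes back at 27. The enol silane 26 is isolated and brominated with NBS (THF, −78 °C) to the bromomethyl ketone F1. The acetal is then hydrolysed (PPTS, acetone–water) to the Z-enal F2. SmI2 (THF, −78 °C, 2 mM) closes the carbocycle by an intramolecular samarium Reformatsky aldol, giving the macrocyclic C3 carbinol F3 as either C3 epimer. Adding CSA to the same flask ionises the allylic C3–O bond and the C10 silyl ether closes the oxolane to give 27, so both rings still form in one pot.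

**Step 14** is the second risk: a Mitsunobu reaction with a weak acid at a hindered carbinol next to the allylic H7 may eliminate. The fallback sets out from 23 and comes back at 25. MsCl and Et3N (CH2Cl2, −20 °C) give the C8 mesylate F4. Caesium angelate (from 24 and Cs2CO3) with 18-crown-6 in toluene at 60 °C then displaces it with inversion to give 25.

**Step 13** is the third risk: the C8 selectivity rests on a chair transition state, and the indium alkoxide could trans-lactonise to the 8,12-lactone. The fallback sets out from 12 and comes back at 23. Copper-catalysed borylation (B2pin2, CuCl, KOAc, LiCl, DMF, rt) gives the allylboronate F5. Warming F5 with 22 in toluene (rt → 50 °C) and a triethanolamine work-up gives 23 through a tight boron chair transition state, with no Lewis-acidic metal alkoxide present.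

Further compounds
F1 | step 15 | (1R,3S)-5-bromo-1-[(2R,3R)-2-[(1Z)-3,3-dimethoxy-2-methylprop-1-en-1-yl]-4-methylidene-5-oxooxolan-3-yl]-3-methyl-4-oxo-3-(triethylsilyloxy)pentyl (2Z)-2-methylbut-2-enoate | C=C1C(=O)O[C@H](/C=C(/C)C(OC)OC)[C@H]1[C@H](OC(=O)/C(C)=C\C)C[C@](C)(O[Si](CC)(CC)CC)C(=O)CBr
F2 | step 15 | (1R,3S)-5-bromo-3-methyl-1-[(2R,3R)-4-methylidene-2-[(1Z)-2-methyl-3-oxoprop-1-en-1-yl]-5-oxooxolan-3-yl]-4-oxo-3-(triethylsilyloxy)pentyl (2Z)-2-methylbut-2-enoate | C=C1C(=O)O[C@H](/C=C(/C)C=O)[C@H]1[C@H](OC(=O)/C(C)=C\C)C[C@](C)(O[Si](CC)(CC)CC)C(=O)CBr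
F3 | step 15 | (6R,7R,8R,10S)-8-angeloyloxy-3-hydroxy-1-oxo-10-(triethylsilyloxy)germacra-4Z,11(13)-dien-12,6-olide (C3 epimers) | C=C1C(=O)O[C@@H]2/C=C(/C)C(O)CC(=O)[C@@](C)(O[Si](CC)(CC)CC)C[C@@H](OC(=O)/C(C)=C\C)[C@@H]12
F4 | step 14 | (1S,3S)-1-[(2R,3S)-2-[(1Z)-3,3-dimethoxy-2-methylprop-1-en-1-yl]-4-methylidene-5-oxooxolan-3-yl]-3-methyl-4-oxo-3-(triethylsilyloxy)pentyl methanesulfonate | C=C1C(=O)O[C@H](/C=C(/C)C(OC)OC)[C@H]1[C@@H](OS(C)(=O)=O)C[C@](C)(O[Si](CC)(CC)CC)C(C)=O
F5 | step 13 | (5R)-5-[(1Z)-3,3-dimethoxy-2-methylprop-1-en-1-yl]-3-[(4,4,5,5-tetramethyl-1,3,2-dioxaborolan-2-yl)methyl]furan-2(5H)-one | O=C1O[C@H](/C=C(/C)C(OC)OC)C=C1CB1OC(C)(C)C(C)(C)O1
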